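Take the two flasks one at a time.

| flask | starting complex | incoming ligand | leaving ligand | remark | time |
|---|---|---|---|---|---|
| green | 0.30 M | 0.60 M | 0.20 M | run made earlier |  |
| west | 0.20 M | 0.200 M | 0.200 M |  | 25 min |
| south-east | 0.20 M | 0.600 M | 0.200 M |  | 12 min |

green run (percent of the starting complex charged)

| time / min | complex with one exchanged / % | complex with two exchanged / % |
|---|---|---|
| 1.00 | 51.6 | 13.2 |
| 2.00 | 56.8 | 18.7 |
| 3.00 | 58.5 | 16.0 |
| 4.00 | 57.4 | 15.1 |
| 5.00 | 55.6 | 13.8 |
| 6.00 | 54.1 | 12.8 |
| 8.00 | 49.4 | 10.7 |

(scatter of a reading: 0.5 percentage points)

- steps under discussion: complex with one exchanged + incoming ligand -> over-reaction product; complex with one exchanged + incoming ligand <-> leaving ligand + complex with two exchanged; starting complex + incoming ligand <-> leaving ligand + complex with one exchanged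
- no earlier run changes the charge of incoming ligand; that part of a forecast is a guess

- the winner by share of complex with one exchanged in all that became complex with one exchanged or complex with two exchanged or over-reaction product; "neither" if no more than 2 percentage points parts them (west / south-east / neither)
- share of complex with one exchanged in all that became complex with one exchanged or complex with two exchanged or over-reaction product, west
- share of complex with one exchanged in all that became complex with one exchanged or complex with two exchanged or over-reaction product, south-east

**What takes the complex with one exchanged away?** Two follow-on steps, and both need incoming ligand. The over-reaction is listed as running one way.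

**How fast is that?** In green the sum of the two exchanged complexes falls from 74.5% at 3.00 min to 60.1% at 8.00 min. From that fall the forecast reads a constant of 0.300 M⁻¹ min⁻¹.

**How does a constant become a share?** While the level of incoming ligand holds steady, the over-reaction is pseudo-first-order, so its rate integrates to a plain decay. The part of the complex with one exchanged that stays is then e to the minus the exposure.

**What level do you take for west?** West charges ligand and complex equally, and I take the forecast's level, 20.0% of the charge. The over-reaction exposure of west, 0.300, is the constant times the level of incoming ligand times the time. So my share for west is 74.1%.

**And south-east?** In south-east a complete first exchange takes a third of the ligand charge and the follow-on steps take more, so I hold the level at 50.0%. Its exposure is 1.08, which is larger than west's, and my share is 34.0%.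

**Where is this weakest?** No earlier run changes the ligand charge, so both levels are guesses, and my rule leaves the complex with two exchanged out. Even so, the gap between my two shares is far wider than the margin of 2 percentage points, so I pick west.

The forecast also names west, but with its own figures, 71% and 36%, and its ground for south-east is that “excess incoming ligand drives both follow-on steps”.

The flasks give west, with 75.2% for west and 31.1% for south-east.

    complex with one exchanged + incoming ligand → over-reaction product (k = 0.340 M⁻¹ min⁻¹)
    complex with one exchanged + incoming ligand ⇌ leaving ligand + complex with two exchanged (K = 0.600, k = 1.30 M⁻¹ min⁻¹)
    starting complex + incoming ligand ⇌ leaving ligand + complex with one exchanged (K = 31.0, k = 2.80 M⁻¹ min⁻¹)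

The main reason is the smaller charge of incoming ligand in west: with the charge of south-east, west drops from 75.2% to 14.9%. With the over-reaction constant of the scheme and the level at 6.00 min, the exposure of south-east becomes 1.21, which gives 29.8%, against the 31.1% of that flask. The neighbour flask, west with 0.050 M of starting complex, ends at 59.9% of its ligand charge; taken at that end level, its exposure is 1.02 and the rule gives 36.1%, where that flask shows 35.4%.

The runs were generated by integration from invented constants; the scatter is artificial.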